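**Retrosynthetic overview**

1. Target 29 ⇐ bromophenol 28 (palladium-catalysed methoxycarbonylation) ⇐ C9 aldehyde 26 (Wolff–Kishner to the C9 methyl) ⇐ C9 ester 24 ⇐ bicyclic keto ester 21 (C8 ketone to C8 methyl by methylenation and hydrogenation; C4 silylmethylene to C4 methylene).
2. Key disconnection: the C9–C10 and C4–C5 bonds of 21 are made in one Mn(OAc)3 oxidative radical cascade from the open-chain α-arylmethyl β-keto ester 20; ring B closes first (6-endo), ring A second (6-exo-dig onto the silylalkyne).
3. Feature that carries the plan: the quaternary C9 with its two one-carbon arms (methyl and arylmethyl CH2), the trans C5–C10 junction of rings A and B, and the exocyclic methylene on C4 correspond to the radical carbon, the (E)-trisubstituted alkene and the alkyne end of a single chain.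
4. 20 ⇐ 8-phenylmenthyl acetoacetate 13, alkylated at its γ-carbon with allylic bromide 9 (from hex-5-yn-1-ol 1 by an (E)-selective Wittig reaction) and at its α-carbon with benzylic bromide 19 (from 5-bromosalicylaldehyde 16).

Key step: step 12

Remark on numbering: decalin carbons are numbered as in the target skeleton (ring A = C1–C5, C10; ring B = C5–C10; C4 exocyclic methylene, C5 angular methyl, C8 secondary methyl, C9 quaternary). β is the face of the C5 methyl group, and C5 is (S) in every bicyclic compound.

Assumption: the geometry of the silylmethylene group in 21–23 is not controlled and is left open, because silicon is removed in step 15.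

Remark on the phenol protecting group: the triisopropylsilyl ether cannot survive hot KOH, so its loss is planned into the Wolff–Kishner step and the final carbonylation is run on the free phenol.

**Route**

Step 1
Reactants: 1 hex-5-yn-1-ol
Product: 4 6-(trimethylsilyl)hex-5-yn-1-ol, via dilithium alkoxide acetylide 2 (not isolated), via bis-silylated hexynol 3 (not isolated)
Conditions: n-BuLi (2.2 equiv), THF, −78 °C; Me3SiCl (2.3 equiv), −78 °C → rt; then 1 M HCl, rt
Reagents that add atoms: chlorotrimethylsilane, C[Si](C)(C)Cl
Why: Double deprotonation gives the alkoxide acetylide, both sites are silylated, and dilute acid hydrolyses only the labile O–Si bond (C-silylation of a terminal alkyne through its dianion).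

Step 2
Reactants: 4 6-(trimethylsilyl)hex-5-yn-1-ol
Product: 5 6-(trimethylsilyl)hex-5-ynal
Conditions: TEMPO (10 mol%), PhI(OAc)2 (1.1 equiv), CH2Cl2, rt
Reagents that add atoms: none
Why: The oxoammonium-mediated oxidation of a primary alcohol stops at the aldehyde and leaves the silylalkyne untouched.

Step 3
Reactants: 5 6-(trimethylsilyl)hex-5-ynal; 6 ethyl 2-(triphenylphosphoranylidene)propanoate
Product: 7 ethyl (E)-2-methyl-8-(trimethylsilyl)oct-2-en-7-ynoate
Conditions: CH2Cl2, 40 °C
Reagents that add atoms: none
Why: Wittig olefination with a stabilised α-methyl ylide should give the trisubstituted (E)-enoate, which fixes the alkene geometry later needed for the trans ring fusion.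

Step 4
Reactants: 7 ethyl (E)-2-methyl-8-(trimethylsilyl)oct-2-en-7-ynoate
Product: 8 (E)-2-methyl-8-(trimethylsilyl)oct-2-en-7-yn-1-ol
Conditions: i-Bu2AlH (2.3 equiv), CH2Cl2, −78 °C; aq. potassium sodium tartrate
Reagents that add atoms: none
Why: Hydride reduction of the conjugated ester in the 1,2-sense gives the allylic alcohol without touching the alkene geometry or the silylalkyne.

Step 5
Reactants: 8 (E)-2-methyl-8-(trimethylsilyl)oct-2-en-7-yn-1-ol
Product: 9 [(E)-8-bromo-7-methyloct-6-en-1-yn-1-yl]trimethylsilane
Conditions: CBr4, PPh3, CH2Cl2, 0 °C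
Reagents that add atoms: carbon tetrabromide, BrC(Br)(Br)Br
Why: Appel bromination displaces the primary allylic oxyphosphonium by SN2, so the position and (E)-geometry of the alkene are kept.

Step 6
Reactants: 10 8-phenylmenthol (the enantiomer that leads to the 5S decalin series in step 12); 11 2,2,6-trimethyl-4H-1,3-dioxin-4-one
Product: 13 8-phenylmenthyl 3-oxobutanoate, via acetylketene 12 (not isolated)
Conditions: xylene, 140 °C, acetone distilled off
Reagents that add atoms: none
Why: Thermal retro-[4+2] of the dioxinone releases acetylketene, which acylates even hindered secondary alcohols (acetoacetylation) without breaking the carbinol C–O bond, so the auxiliary keeps its configuration.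

Step 7
Reactants: 13 8-phenylmenthyl 3-oxobutanoate; 9 [(E)-8-bromo-7-methyloct-6-en-1-yn-1-yl]trimethylsilane
Product: 15 8-phenylmenthyl (E)-6-methyl-3-oxo-12-(trimethylsilyl)dodec-6-en-11-ynoate, via acetoacetate dianion 14 (not isolated)
Conditions: LiN(i-Pr)2 (2.2 equiv), THF, −78 → 0 °C; then 9, 0 °C → rt; aq. NH4Cl
Reagents that add atoms: none
Why: In the acetoacetate dianion alkylation only the more basic terminal (γ) carbanion attacks the primary allylic bromide by SN2, which places the ketone two carbons from the alkene and keeps the (E)-geometry.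

Step 8
Reactants: 16 5-bromosalicylaldehyde
Product: 17 5-bromo-2-[(triisopropylsilyl)oxy]benzaldehyde
Conditions: i-Pr3SiCl, imidazole, DMF, rt
Reagents that add atoms: chlorotriisopropylsilane, CC(C)[Si](Cl)(C(C)C)C(C)C
Why: Imidazole-promoted silylation of the phenol gives a bulky aryl silyl ether that withstands the carbonate base, trivalent manganese, ylide, hydride and oxidant used later.

Step 9
Reactants: 17 5-bromo-2-[(triisopropylsilyl)oxy]benzaldehyde
Product: 18 {5-bromo-2-[(triisopropylsilyl)oxy]phenyl}methanol
Conditions: NaBH4, MeOH/THF, 0 °C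
Reagents that add atoms: none
Why: Borohydride reduction of the aldehyde at 0 °C gives the benzylic alcohol and leaves the hindered silyl ether and the aryl bromide intact.

Step 10
Reactants: 18 {5-bromo-2-[(triisopropylsilyl)oxy]phenyl}methanol
Product: 19 [4-bromo-2-(bromomethyl)phenoxy]triisopropylsilane
Conditions: CBr4, PPh3, CH2Cl2, 0 °C
Reagents that add atoms: carbon tetrabromide, BrC(Br)(Br)Br
Why: Appel bromination of the primary benzylic alcohol under neutral conditions gives the benzylic bromide with the silyl ether untouched.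

Step 11
Reactants: 15 8-phenylmenthyl (E)-6-methyl-3-oxo-12-(trimethylsilyl)dodec-6-en-11-ynoate; 19 [4-bromo-2-(bromomethyl)phenoxy]triisopropylsilane
Product: 20 8-phenylmenthyl (E)-2-{[5-bromo-2-(triisopropylsilyloxy)phenyl]methyl}-6-methyl-3-oxo-12-(trimethylsilyl)dodec-6-en-11-ynoate (C2 epimer mixture)
Conditions: K2CO3 (2 equiv), Bu4NI (10 mol%), acetone, 50 °C
Reagents that add atoms: none
Why: C-Alkylation of the β-keto ester enolate with the reactive benzylic bromide installs the arylmethyl arm at C2, and the new centre is enolisable so that both epimers lead to the same radical in step 12.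

Step 12
Reactants: 20 8-phenylmenthyl (E)-2-{[5-bromo-2-(triisopropylsilyloxy)phenyl]methyl}-6-methyl-3-oxo-12-(trimethylsilyl)dodec-6-en-11-ynoate
Product: 21 8-phenylmenthyl 9α-{[5-bromo-2-(triisopropylsilyloxy)phenyl]methyl}-5β-methyl-8-oxo-4-[(trimethylsilyl)methylidene]-trans-decalin-9β-carboxylate (10α-H)
Conditions: Mn(OAc)3·2H2O (2.5 equiv), degassed EtOH (0.02 M), 60 °C, Ar
Reagents that add atoms: none
Why: Mn(OAc)3 (trivalent manganese) enolises 20 and oxidises the enolate to the electrophilic C9 radical, which adds 6-endo-trig to C10 of the (E)-trisubstituted alkene to close ring B; the tertiary C5 radical so formed closes ring A by 6-exo-dig addition to the silylalkyne, and the α-silyl vinyl radical takes a hydrogen atom from ethanol, the 1-hydroxyethyl radical being oxidised by the second equivalent of Mn(OAc)3. The closest known reaction type is the Mn(OAc)3-mediated oxidative free-radical polycyclisation of unsaturated α-alkyl β-keto esters to trans-fused rings, run in ethanol when a vinyl radical ends the cascade. C5 and C10 are set together by the chair transition state of the (E)-alkene (angular methyl and C10–H trans), and C9 by the radical conformer in which the ketone carbonyl points away from the ester, so that the ester ends axial (β, cis to the C5 methyl) and the arylmethyl group equatorial. The absolute sense comes from the auxiliary, whose phenyl ring lies over one face of the planar keto ester radical so that C10 bonds to the open face, which for the ester of the appropriate handedness, with its ester carbonyl s-cis to C8, should be the face leading to the 5S series. The step needs 6-endo closure ahead of 5-exo closure, cyclisation of the C5 radical faster than its oxidation, and one radical face; these are secured by the alkene substitution pattern with the ketone inside ring B, by leaving out Cu(OAc)2 and working dilute, and by the 8-phenylmenthyl ester.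

Step 13
Reactants: 21 bicyclic keto ester
Product: 22 8-phenylmenthyl 9α-{[5-bromo-2-(triisopropylsilyloxy)phenyl]methyl}-5β-methyl-8-methylidene-4-[(trimethylsilyl)methylidene]-trans-decalin-9β-carboxylate
Conditions: Ph3PCH3Br (4 equiv), KN(SiMe3)2 (3.8 equiv), toluene, 0 °C; then 21, 80 °C
Reagents that add atoms: methyltriphenylphosphonium bromide, C[P+](c1ccccc1)(c1ccccc1)c1ccccc1.[Br-]
Why: Wittig methylenation with an excess of Ph3P=CH2 at elevated temperature should convert the hindered C8 ketone, since C9 is quaternary and cannot epimerise and enolisation towards C7 is reversible.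

Step 14
Reactants: 22 C8 methylidene ester
Product: 23 8-phenylmenthyl 9α-{[5-bromo-2-(triisopropylsilyloxy)phenyl]methyl}-5β,8β-dimethyl-4-[(trimethylsilyl)methylidene]-trans-decalin-9β-carboxylate (8α-H)
Conditions: H2 (4 atm), RhCl(PPh3)3 (10 mol%), benzene/EtOH 1:1, 40 °C
Reagents that add atoms: none
Why: Homogeneous hydrogenation with RhCl(PPh3)3 reduces only the 1,1-disubstituted C8 methylene (the trisubstituted silylated C4 alkene and the aryl bromide are inert), and hydrogen is delivered to the α face because the β face is screened by the axial C9 ester, which sets the equatorial 8β-methyl group.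

Step 15
Reactants: 23 C4 silylmethylidene ester
Product: 24 8-phenylmenthyl 9α-{[5-bromo-2-(triisopropylsilyloxy)phenyl]methyl}-5β,8β-dimethyl-4-methylidene-trans-decalin-9β-carboxylate
Conditions: CF3CO2H (5 equiv), CH2Cl2, −20 → 0 °C; aq. NaHCO3
Reagents that add atoms: none
Why: Protodesilylation of the vinylsilane proceeds by ipso protonation to the tertiary β-silyl cation at C4, which loses silicon faster than it can rearrange and leaves the exocyclic C4 methylene, while the aryl silyl ether and the ester tolerate cold CF3CO2H.

Step 16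
Reactants: 24 C4 methylidene ester
Product: 25 [9α-{[5-bromo-2-(triisopropylsilyloxy)phenyl]methyl}-5β,8β-dimethyl-4-methylidene-trans-decalin-9β-yl]methanol
Conditions: LiAlH4 (3 equiv), THF, 0 → 40 °C; aqueous work-up
Reagents that add atoms: none
Why: Hydride reduction of the hindered ester gives the neopentyl C9 carbinol and releases the auxiliary 10 for recovery, with no stereocentre touched.

Step 17
Reactants: 25 C9 carbinol
Product: 26 9α-{[5-bromo-2-(triisopropylsilyloxy)phenyl]methyl}-5β,8β-dimethyl-4-methylidene-trans-decalin-9β-carbaldehyde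
Conditions: Dess–Martin periodinane (1.5 equiv), CH2Cl2, rt
Reagents that add atoms: none
Why: Dess–Martin oxidation takes the hindered primary alcohol to the aldehyde under near-neutral conditions, and the aldehyde has no α-hydrogen and cannot epimerise.

Step 18
Reactants: 26 C9 aldehyde
Product: 28 4-bromo-2-{[(1R,2S,4aS,8aS)-1,2,4a-trimethyl-5-methylidenedecahydronaphthalen-1-yl]methyl}phenol, via silyl ether hydrazone 27 (not isolated)
Conditions: N2H4·H2O (10 equiv), diethylene glycol, 130 °C; then KOH (10 equiv), 200 °C, Ar; 1 M HCl work-up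
Reagents that add atoms: none
Why: Wolff–Kishner reduction (Huang–Minlon procedure) turns the C9 aldehyde into the C9 methyl group through its hydrazone, and the hot KOH cleaves the aryl silyl ether at the same time as planned, while the aryl bromide and the isolated alkene are inert under argon.

Step 19
Reactants: 28 bromophenol
Product: 29 dictyoceratin C, methyl 4-hydroxy-3-{[(1R,2S,4aS,8aS)-1,2,4a-trimethyl-5-methylidenedecahydronaphthalen-1-yl]methyl}benzoate
Conditions: Pd(OAc)2 (10 mol%), Fe(C5H4PPh2)2 (dppf, 20 mol%), CO (3 atm), Et3N (3 equiv), MeOH/DMF 1:1, 80 °C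
Reagents that add atoms: carbon monoxide, [C-]#[O+]; methanol, CO
Why: Palladium-catalysed alkoxycarbonylation of the aryl bromide (oxidative addition to zerovalent palladium, CO insertion, methanolysis of the acyl complex) gives the methyl ester para to the free phenol, which this reaction tolerates, and the remote alkene is not involved.

**Compound list**

1 | hex-5-yn-1-ol | C#CCCCCO | starting material
2 | dilithium alkoxide acetylide of hex-5-yn-1-ol (not isolated) | [Li+].[Li+].[C-]#CCCCC[O-] | intermediate
3 | trimethyl{[6-(trimethylsilyl)hex-5-yn-1-yl]oxy}silane (not isolated) | C[Si](C)(C)C#CCCCCO[Si](C)(C)C | intermediate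
4 | 6-(trimethylsilyl)hex-5-yn-1-ol | C[Si](C)(C)C#CCCCCO | intermediate
5 | 6-(trimethylsilyl)hex-5-ynal | C[Si](C)(C)C#CCCCC=O | intermediate
6 | ethyl 2-(triphenylphosphoranylidene)propanoate | CCOC(=O)C(C)=P(c1ccccc1)(c1ccccc1)c1ccccc1 | starting material
7 | ethyl (E)-2-methyl-8-(trimethylsilyl)oct-2-en-7-ynoate | CCOC(=O)/C(C)=C/CCCC#C[Si](C)(C)C | intermediate
8 | (E)-2-methyl-8-(trimethylsilyl)oct-2-en-7-yn-1-ol | OC/C(C)=C/CCCC#C[Si](C)(C)C | intermediate
9 | [(E)-8-bromo-7-methyloct-6-en-1-yn-1-yl]trimethylsilane | BrC/C(C)=C/CCCC#C[Si](C)(C)C | intermediate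
10 | 8-phenylmenthol, 5-methyl-2-(2-phenylpropan-2-yl)cyclohexan-1-ol (one enantiomer; hand of the auxiliary not drawn here or in its esters) | CC(C)(c1ccccc1)C1CCC(C)CC1O | starting material
11 | 2,2,6-trimethyl-4H-1,3-dioxin-4-one | CC1=CC(=O)OC(C)(C)O1 | starting material
12 | acetylketene (not isolated) | CC(=O)C=C=O | intermediate
13 | 8-phenylmenthyl 3-oxobutanoate | CC(=O)CC(=O)OC1CC(C)CCC1C(C)(C)c1ccccc1 | intermediate
14 | dilithium dianion of 13 (not isolated) | [Li+].[Li+].C=C([O-])C=C([O-])OC1CC(C)CCC1C(C)(C)c1ccccc1 | intermediate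
15 | 8-phenylmenthyl (E)-6-methyl-3-oxo-12-(trimethylsilyl)dodec-6-en-11-ynoate | C[Si](C)(C)C#CCCC/C=C(\C)CCC(=O)CC(=O)OC1CC(C)CCC1C(C)(C)c1ccccc1 | intermediate
16 | 5-bromosalicylaldehyde | O=Cc1cc(Br)ccc1O | starting material
17 | 5-bromo-2-[(triisopropylsilyl)oxy]benzaldehyde | O=Cc1cc(Br)ccc1O[Si](C(C)C)(C(C)C)C(C)C | intermediate
18 | {5-bromo-2-[(triisopropylsilyl)oxy]phenyl}methanol | OCc1cc(Br)ccc1O[Si](C(C)C)(C(C)C)C(C)C | intermediate
19 | [4-bromo-2-(bromomethyl)phenoxy]triisopropylsilane | BrCc1cc(Br)ccc1O[Si](C(C)C)(C(C)C)C(C)C | intermediate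
20 | 8-phenylmenthyl (E)-2-{[5-bromo-2-(triisopropylsilyloxy)phenyl]methyl}-6-methyl-3-oxo-12-(trimethylsilyl)dodec-6-en-11-ynoate, C2 epimer mixture | C[Si](C)(C)C#CCCC/C=C(\C)CCC(=O)C(Cc1cc(Br)ccc1O[Si](C(C)C)(C(C)C)C(C)C)C(=O)OC1CC(C)CCC1C(C)(C)c1ccccc1 | intermediate
21 | trans-decalin keto ester: C8 ketone, 9β (axial) 8-phenylmenthyl ester, 9α arylmethyl, 5β-methyl, 10α-H, C4 (trimethylsilyl)methylidene | C[Si](C)(C)C=C1CCC[C@H]2[C@](C(=O)OC3CC(C)CCC3C(C)(C)c3ccccc3)(Cc3cc(Br)ccc3O[Si](C(C)C)(C(C)C)C(C)C)C(=O)CC[C@]12C | intermediate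
22 | as 21 with C8 methylidene in place of the ketone | C[Si](C)(C)C=C1CCC[C@H]2[C@](C(=O)OC3CC(C)CCC3C(C)(C)c3ccccc3)(Cc3cc(Br)ccc3O[Si](C(C)C)(C(C)C)C(C)C)C(=C)CC[C@]12C | intermediate
23 | as 22 with 8β-methyl, 8α-H | C[Si](C)(C)C=C1CCC[C@H]2[C@](C(=O)OC3CC(C)CCC3C(C)(C)c3ccccc3)(Cc3cc(Br)ccc3O[Si](C(C)C)(C(C)C)C(C)C)[C@@H](C)CC[C@]12C | intermediate
24 | as 23 with C4 methylidene (silicon removed) | C=C1CCC[C@H]2[C@](C(=O)OC3CC(C)CCC3C(C)(C)c3ccccc3)(Cc3cc(Br)ccc3O[Si](C(C)C)(C(C)C)C(C)C)[C@@H](C)CC[C@]12C | intermediate
25 | 9β-hydroxymethyl compound (auxiliary removed) | C=C1CCC[C@H]2[C@](CO)(Cc3cc(Br)ccc3O[Si](C(C)C)(C(C)C)C(C)C)[C@@H](C)CC[C@]12C | intermediate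
26 | 9β-carbaldehyde | C=C1CCC[C@H]2[C@](C=O)(Cc3cc(Br)ccc3O[Si](C(C)C)(C(C)C)C(C)C)[C@@H](C)CC[C@]12C | intermediate
27 | hydrazone of 26 (not isolated) | C=C1CCC[C@H]2[C@](C=NN)(Cc3cc(Br)ccc3O[Si](C(C)C)(C(C)C)C(C)C)[C@@H](C)CC[C@]12C | intermediate
28 | 4-bromo-2-{[(1R,2S,4aS,8aS)-1,2,4a-trimethyl-5-methylidenedecahydronaphthalen-1-yl]methyl}phenol | C=C1CCC[C@H]2[C@](C)(Cc3cc(Br)ccc3O)[C@@H](C)CC[C@]12C | intermediate
29 | dictyoceratin C | C=C1CCC[C@H]2[C@](C)(Cc3cc(C(=O)OC)ccc3O)[C@@H](C)CC[C@]12C | target

**Totals**

Total step count: 19. Longest linear sequence: 15 steps (steps 1–5, 7, 11–19).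

**Steps most likely to fail**

Step 12. The tertiary C5 radical may be intercepted (oxidised by trivalent manganese, or reduced by hydrogen transfer) before the 6-exo-dig closure, and enolisation of the hindered α-substituted keto ester may be slow, so that conversion stalls or facial control erodes at the temperature required. The fallback sets out from 20 and comes back at 21, and makes the same radical reductively. Compound 20 is deprotonated (NaH, THF, 0 °C) and brominated with N-bromosuccinimide (−78 °C) to 8-phenylmenthyl (E)-2-bromo-2-{[5-bromo-2-(triisopropylsilyloxy)phenyl]methyl}-6-methyl-3-oxo-12-(trimethylsilyl)dodec-6-en-11-ynoate F1. Slow addition of (Me3Si)3SiH with Et3B and a trace of air in benzene at room temperature abstracts the activated bromine, the C9 radical passes through the same two closures with no oxidant present, and the vinyl radical is reduced by the silane to give 21.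

Step 15. The acid may move the new C4 exocyclic alkene into ring A, or trigger a 1,2-methyl shift from C5 through the C4 cation. The fallback sets out from 23 and comes back at 24, and avoids protic acid. N-Iodosuccinimide in MeCN/ClCH2CN at 0 °C replaces silicon by iodine (iododesilylation) to give the C4 iodomethylidene analogue of 23 F3. Bu3SnH with Pd(PPh3)4 (catalytic, THF, room temperature) then exchanges the vinylic iodine for hydrogen, the electron-rich aryl bromide reacting far more slowly, and gives 24.

Step 13. Deprotonation of the shielded C8 ketone at C7 by the basic ylide may outrun addition, so that the ketone is returned. The fallback sets out from 21 and comes back at 22, and uses a two-stage Peterson olefination. Me3SiCH2Li with anhydrous CeCl3 (THF, −78 °C), a small and weakly basic nucleophile, adds to the C8 ketone from the α face to give the 8β-hydroxy-8α-[(trimethylsilyl)methyl] derivative of 21 F2. BF3·OEt2 (CH2Cl2, −78 °C) then eliminates the silanol in the anti sense to give 22.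

**Further compounds**

F1 | step 12 | 8-phenylmenthyl (E)-2-bromo-2-{[5-bromo-2-(triisopropylsilyloxy)phenyl]methyl}-6-methyl-3-oxo-12-(trimethylsilyl)dodec-6-en-11-ynoate (C2 epimer mixture) | C[Si](C)(C)C#CCCC/C=C(\C)CCC(=O)C(Br)(Cc1cc(Br)ccc1O[Si](C(C)C)(C(C)C)C(C)C)C(=O)OC1CC(C)CCC1C(C)(C)c1ccccc1
F2 | step 13 | 8β-hydroxy-8α-[(trimethylsilyl)methyl] derivative of 21 | C[Si](C)(C)C=C1CCC[C@H]2[C@](C(=O)OC3CC(C)CCC3C(C)(C)c3ccccc3)(Cc3cc(Br)ccc3O[Si](C(C)C)(C(C)C)C(C)C)[C@@](C[Si](C)(C)C)(O)CC[C@]12C
F3 | step 15 | C4 iodomethylidene analogue of 23 | IC=C1CCC[C@H]2[C@](C(=O)OC3CC(C)CCC3C(C)(C)c3ccccc3)(Cc3cc(Br)ccc3O[Si](C(C)C)(C(C)C)C(C)C)[C@@H](C)CC[C@]12C
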